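**Retrosynthetic overview**

- The strategy rests on ring A (C4a, C5–C8, C8a): four contiguous oxygens on C5–C8, with the C5 hydroxyl para to the C8 methoxyl. This is the pattern a squarate-derived 4-alkenyl-4-methoxycyclobutenone gives on thermal ring expansion.
- Last disconnection: the four O-benzyl groups (C7, C3', C4', C5'). Before it, the C4a–C5 bond: ring A is opened back to a 4-(4-oxopyran-2-yl)-4-methoxycyclobutenone (4π opening, then 6π closure in the forward sense).
- The C7 benzyloxyl is placed on the cyclobutenone by hydrolysis of the vinylogous methyl ester and Mitsunobu benzylation of the resulting symmetric enol. The C8–C8a bond comes from addition of the C6-lithiated pyranone to dimethyl squarate, with O-methylation in the flask.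
- The 2-aryl-3-methoxy-4-pyranone (rings C and B) comes from pyromeconic acid by C2 bromination, O-methylation and Suzuki coupling.
- Ring order: ring C is bought, ring B is attached in step 3, ring A is formed last in step 7.

Key step: step 7

Assumption: pyromeconic acid and the tribenzyloxyphenylboronic acid are taken as purchased. The cyclobutenone intermediates are racemic at their quaternary carbon, which becomes the planar C8 in the key step, so no stereocontrol is needed; the target has no stereocentre.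

**Route**

Step 1
Reactants: 1 3-hydroxy-4H-pyran-4-one (pyromeconic acid)
Product: 2 2-bromo-3-hydroxy-4H-pyran-4-one
Conditions: NBS, MeCN, 0 °C → rt, dark
Reagents that add atoms: N-bromosuccinimide, O=C1CCC(=O)N1Br
Why: Electrophilic bromination of the enolic 3-hydroxy-4-pyranone should occur at C2, the β-carbon of the enol and the only position ortho to the hydroxyl, as in the ortho-halogenation of kojic acid and related 3-hydroxy-4-pyranones.

Step 2
Reactants: 2 2-bromo-3-hydroxy-4H-pyran-4-one
Product: 3 2-bromo-3-methoxy-4H-pyran-4-one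
Conditions: MeI, K2CO3, acetone, 50 °C
Reagents that add atoms: iodomethane, CI
Why: Williamson O-methylation of the acidic enolic hydroxyl with a weak base should leave the vinylogous acyl bromide untouched.

Step 3
Reactants: 3 2-bromo-3-methoxy-4H-pyran-4-one; 4 [3,4,5-tris(benzyloxy)phenyl]boronic acid
Product: 5 3-methoxy-2-[3,4,5-tris(benzyloxy)phenyl]-4H-pyran-4-one
Conditions: Pd(PPh3)4 (5 mol %), K2CO3, 1,4-dioxane/H2O, 85 °C
Reagents that add atoms: none
Why: Suzuki–Miyaura coupling; the C2–Br bond is of the β-bromo-enone type and adds readily to zerovalent palladium, and the benzyl ethers and the pyranone tolerate aqueous carbonate at this temperature.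

Step 4
Reactants: 5 3-methoxy-2-[3,4,5-tris(benzyloxy)phenyl]-4H-pyran-4-one; 6 dimethyl squarate (3,4-dimethoxycyclobut-3-ene-1,2-dione)
Product: 9 2,3,4-trimethoxy-4-{5-methoxy-4-oxo-6-[3,4,5-tris(benzyloxy)phenyl]-4H-pyran-2-yl}cyclobut-2-en-1-one (racemic), via C6-lithiated pyranone 7 (not isolated), via lithium alkoxide 8 (not isolated)
Conditions: LiTMP (lithium 2,2,6,6-tetramethylpiperidide, from TMPH and n-BuLi), THF, −78 °C; cannulate into 6, THF, −78 °C; MeOTf, −78 → 0 °C
Reagents that add atoms: methyl trifluoromethanesulfonate, COS(=O)(=O)C(F)(F)F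
Why: Deprotonation with the hindered amide base should remove the C6–H α to the ring oxygen (the known site of lithiation of chromones and γ-pyranones that carry a hydrogen there), the vinyllithium 7 adds 1,2 to one of the two equivalent squarate carbonyls, and the tertiary lithium alkoxide 8 is O-methylated in the flask by methyl triflate, the usual protection of squarate adducts before ring expansion; the new quaternary centre forms racemic and is lost in step 7.

Step 5
Reactants: 9 2,3,4-trimethoxy-4-{5-methoxy-4-oxo-6-[3,4,5-tris(benzyloxy)phenyl]-4H-pyran-2-yl}cyclobut-2-en-1-one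
Product: 11 3-hydroxy-2,4-dimethoxy-4-{5-methoxy-4-oxo-6-[3,4,5-tris(benzyloxy)phenyl]-4H-pyran-2-yl}cyclobut-2-en-1-one (racemic), via lithium enolate 10 (not isolated)
Conditions: LiOH (1.1 equiv), THF/H2O, 0 °C; then cold 1 M HCl to pH 2–3, extract
Reagents that add atoms: lithium hydroxide, [Li+].[OH-]
Why: Saponification of a vinylogous ester by addition–elimination: hydroxide adds to C3, the β-carbon of the alkoxy-enone, and expels methoxide, whereas the C2 methoxyl (α to the carbonyl) and the C4 methoxyl cannot be displaced this way, and the delocalised enolate 10 is inert to further attack.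

Step 6
Reactants: 11 3-hydroxy-2,4-dimethoxy-4-{5-methoxy-4-oxo-6-[3,4,5-tris(benzyloxy)phenyl]-4H-pyran-2-yl}cyclobut-2-en-1-one
Product: 12 3-(benzyloxy)-2,4-dimethoxy-4-{5-methoxy-4-oxo-6-[3,4,5-tris(benzyloxy)phenyl]-4H-pyran-2-yl}cyclobut-2-en-1-one (racemic)
Conditions: BnOH, PPh3, DIAD, THF, 0 °C → rt
Reagents that add atoms: benzyl alcohol, OCc1ccccc1
Why: Mitsunobu O-alkylation of a strongly acidic enol; the enolate of 11 has a mirror plane through C2 and C4, so benzylation at either oxygen gives the same constitution (the two products are enantiomers), which places the benzyloxyl β and the methoxyl α to the carbonyl without a regiochemical choice.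

Step 7
Reactants: 12 3-(benzyloxy)-2,4-dimethoxy-4-{5-methoxy-4-oxo-6-[3,4,5-tris(benzyloxy)phenyl]-4H-pyran-2-yl}cyclobut-2-en-1-one
Product: 15 7-(benzyloxy)-5-hydroxy-3,6,8-trimethoxy-2-[3,4,5-tris(benzyloxy)phenyl]-4H-chromen-4-one, via dienylketene 13 (not isolated), via keto tautomer 14 (not isolated)
Conditions: degassed toluene, 0.02 M, 110 °C (sealed tube, up to 140 °C if slow)
Reagents that add atoms: none
Why: Proposed new method: the closest known reaction type is the Moore-type thermal ring expansion of 4-alkenyl-, 4-aryl- and 4-heteroaryl-4-alkoxycyclobutenones to para-alkoxyphenols, and here the ring C=C bond of a γ-pyranone that carries the cyclobutenone (the future C8a=C4a) is asked to serve as the alkenyl partner. Conrotatory 4π opening of the C1–C4 bond of 12 gives the dienylketene 13, whose electrophilic ketene carbon lies next to the pyranone CH carbon, the nucleophilic α-carbon of the vinylogous ester. A thermally allowed disrotatory 6π electrocyclisation forms the C4a–C5 bond and closes ring A as the dienone 14, a β-diketone whose C4a–H enolises at once to the phenol 15, held by the hydrogen bond to the C4 carbonyl. The step needs outward rotation of the C4 methoxyl so that the pyranonyl group turns inward toward the ketene; donor substituents at C4 of cyclobutenones rotate outward, which should secure the Z-dienylketene. No stereocentre is formed, and the C6 methoxyl and C7 benzyloxyl follow from their α and β places on the cyclobutenone. The pyranone has much less aromatic stabilisation to give up than the benzene and furan rings known to take part, which is why closure is expected in this temperature range.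

Step 8
Reactants: 15 7-(benzyloxy)-5-hydroxy-3,6,8-trimethoxy-2-[3,4,5-tris(benzyloxy)phenyl]-4H-chromen-4-one
Product: 16 5,7-dihydroxy-3,6,8-trimethoxy-2-(3,4,5-trihydroxyphenyl)-4H-chromen-4-one (target)
Conditions: H2 (1 atm), 10% Pd/C, THF/MeOH, rt; filter under argon
Reagents that add atoms: none
Why: Catalytic hydrogenolysis should cleave the four aryl benzyl ethers (C7, C3', C4', C5') while the methyl ethers, the chelated C5 hydroxyl and the chromone ring are stable under one atmosphere of hydrogen at room temperature.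

**Compound list**

1 | 3-hydroxy-4H-pyran-4-one (pyromeconic acid) | O=c1ccocc1O | starting material
2 | 2-bromo-3-hydroxy-4H-pyran-4-one | O=c1ccoc(Br)c1O | intermediate
3 | 2-bromo-3-methoxy-4H-pyran-4-one | COc1c(Br)occc1=O | intermediate
4 | [3,4,5-tris(benzyloxy)phenyl]boronic acid | OB(O)c1cc(OCc2ccccc2)c(OCc2ccccc2)c(OCc2ccccc2)c1 | starting material
5 | 3-methoxy-2-[3,4,5-tris(benzyloxy)phenyl]-4H-pyran-4-one | COc1c(-c2cc(OCc3ccccc3)c(OCc3ccccc3)c(OCc3ccccc3)c2)occc1=O | intermediate
6 | dimethyl squarate (3,4-dimethoxycyclobut-3-ene-1,2-dione) | COC1=C(OC)C(=O)C1=O | starting material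
7 | {5-methoxy-4-oxo-6-[3,4,5-tris(benzyloxy)phenyl]-4H-pyran-2-yl}lithium | [Li]c1cc(=O)c(OC)c(-c2cc(OCc3ccccc3)c(OCc3ccccc3)c(OCc3ccccc3)c2)o1 | intermediate (not isolated)
8 | lithium 2,3-dimethoxy-1-{5-methoxy-4-oxo-6-[3,4,5-tris(benzyloxy)phenyl]-4H-pyran-2-yl}-4-oxocyclobut-2-en-1-olate | [Li+].[O-]C1(c2cc(=O)c(OC)c(-c3cc(OCc4ccccc4)c(OCc4ccccc4)c(OCc4ccccc4)c3)o2)C(OC)=C(OC)C1=O | intermediate (not isolated)
9 | 2,3,4-trimethoxy-4-{5-methoxy-4-oxo-6-[3,4,5-tris(benzyloxy)phenyl]-4H-pyran-2-yl}cyclobut-2-en-1-one (racemic) | COC1=C(OC)C(OC)(c2cc(=O)c(OC)c(-c3cc(OCc4ccccc4)c(OCc4ccccc4)c(OCc4ccccc4)c3)o2)C1=O | intermediate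
10 | lithium 2,4-dimethoxy-4-{5-methoxy-4-oxo-6-[3,4,5-tris(benzyloxy)phenyl]-4H-pyran-2-yl}-3-oxocyclobut-1-en-1-olate | [Li+].[O-]C1=C(OC)C(=O)C1(OC)c1cc(=O)c(OC)c(-c2cc(OCc3ccccc3)c(OCc3ccccc3)c(OCc3ccccc3)c2)o1 | intermediate (not isolated)
11 | 3-hydroxy-2,4-dimethoxy-4-{5-methoxy-4-oxo-6-[3,4,5-tris(benzyloxy)phenyl]-4H-pyran-2-yl}cyclobut-2-en-1-one (racemic) | COC1=C(O)C(OC)(c2cc(=O)c(OC)c(-c3cc(OCc4ccccc4)c(OCc4ccccc4)c(OCc4ccccc4)c3)o2)C1=O | intermediate
12 | 3-(benzyloxy)-2,4-dimethoxy-4-{5-methoxy-4-oxo-6-[3,4,5-tris(benzyloxy)phenyl]-4H-pyran-2-yl}cyclobut-2-en-1-one (racemic; key-step precursor) | COC1=C(OCc2ccccc2)C(OC)(c2cc(=O)c(OC)c(-c3cc(OCc4ccccc4)c(OCc4ccccc4)c(OCc4ccccc4)c3)o2)C1=O | intermediate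
13 | (3Z)-3-(benzyloxy)-2,4-dimethoxy-4-{5-methoxy-4-oxo-6-[3,4,5-tris(benzyloxy)phenyl]-4H-pyran-2-yl}buta-1,3-dien-1-one (dienylketene) | O=C=C(OC)/C(OCc1ccccc1)=C(/OC)c1cc(=O)c(OC)c(-c2cc(OCc3ccccc3)c(OCc3ccccc3)c(OCc3ccccc3)c2)o1 | intermediate (not isolated)
14 | 7-(benzyloxy)-3,6,8-trimethoxy-2-[3,4,5-tris(benzyloxy)phenyl]-4aH-chromene-4,5-dione (keto tautomer, racemic) | COC1=C(OCc2ccccc2)C(OC)=C2OC(-c3cc(OCc4ccccc4)c(OCc4ccccc4)c(OCc4ccccc4)c3)=C(OC)C(=O)C2C1=O | intermediate (not isolated)
15 | 7-(benzyloxy)-5-hydroxy-3,6,8-trimethoxy-2-[3,4,5-tris(benzyloxy)phenyl]-4H-chromen-4-one | COc1c(OCc2ccccc2)c(OC)c2oc(-c3cc(OCc4ccccc4)c(OCc4ccccc4)c(OCc4ccccc4)c3)c(OC)c(=O)c2c1O | intermediate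
16 | 5,7-dihydroxy-3,6,8-trimethoxy-2-(3,4,5-trihydroxyphenyl)-4H-chromen-4-one | COc1c(O)c(OC)c2oc(-c3cc(O)c(O)c(O)c3)c(OC)c(=O)c2c1O | target

**Step count**

Total steps: 8. Longest linear sequence: 8 steps (1 → 16); 4 and 6 enter as purchased materials.

**Steps most likely to fail**

Step 7. Process at risk: after ring opening the dienylketene may not close onto the pyranone C=C bond (reversion to 12, ketene dimerisation, capture by adventitious nucleophiles), or the methoxyl may rotate inward so that ketene and pyranone never meet. The fallback uses known chemistry, sets out from dimethyl squarate 6 and returns at 15. Ring A is still made by squarate ring expansion, but onto a plain alkoxyvinyl group, the established case, and ring C is built afterwards by a Baker–Venkataraman sequence.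
- 1-Methoxyvinyllithium (methyl vinyl ether, t-BuLi, THF, −78 → 0 °C) is added to 6 at −78 °C and the alkoxide is methylated in the flask with MeOTf to give 2,3,4-trimethoxy-4-(1-methoxyethenyl)cyclobut-2-en-1-one F1.
- LiOH (THF/H2O, 0 °C) exchanges the vinylogous ester methoxyl and gives lithium 2,4-dimethoxy-4-(1-methoxyethenyl)-3-oxocyclobut-1-en-1-olate F2. This is dried and O-benzylated without acidification, since the enol ether would not survive acid (BnBr, DMF, rt), to 3-(benzyloxy)-2,4-dimethoxy-4-(1-methoxyethenyl)cyclobut-2-en-1-one F3.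
- Heating F3 in toluene (110 °C) should give 3-(benzyloxy)-2,4,5-trimethoxyphenol F4 by the 4-alkenylcyclobutenone ring expansion.
- Friedel–Crafts acylation at the one free ring position (methoxyacetic anhydride, BF3·OEt2, CH2Cl2, 0 °C → rt) gives 1-[4-(benzyloxy)-2-hydroxy-3,5,6-trimethoxyphenyl]-2-methoxyethan-1-one F5.
- Its dianion (LiN(SiMe3)2, THF, −78 °C) is C-aroylated with 3,4,5-tris(benzyloxy)benzoyl chloride to 1-[4-(benzyloxy)-2-hydroxy-3,5,6-trimethoxyphenyl]-2-methoxy-3-[3,4,5-tris(benzyloxy)phenyl]propane-1,3-dione F6.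
- Cyclodehydration (TsOH, toluene, 80 °C) gives 7-(benzyloxy)-3,5,6,8-tetramethoxy-2-[3,4,5-tris(benzyloxy)phenyl]-4H-chromen-4-one F7.
- Chelation-controlled cleavage of the peri C5 methyl ether (AlCl3, MeCN, rt) returns 15, which goes on to step 8.

Step 4. Process at risk: the C6-lithio species 7 may be consumed by addition to pyranone that is not yet metalated, or by fragmentation after competing deprotonation next to the carbonyl; the amine set free may also compete with the alkoxide for MeOTf. The fallback sets out from 5 and returns at 7, and separates metalation from C–C bond formation.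
- 5 is zincated α to the ring oxygen with TMPZnCl·LiCl (THF, 25 °C) to chloro{5-methoxy-4-oxo-6-[3,4,5-tris(benzyloxy)phenyl]-4H-pyran-2-yl}zinc F8, an organozinc that does not add to pyranones.
- Iodolysis (I2, THF, 0 °C) gives 2-iodo-5-methoxy-6-[3,4,5-tris(benzyloxy)phenyl]-4H-pyran-4-one F9, which is isolable and shows the site of metalation.
- Iodine–lithium exchange (t-BuLi, 2 equiv, THF/Et2O, −100 °C) then gives 7 free of amine and of unmetalated pyranone, and the route continues with 6 and MeOTf as in step 4.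

Step 5. Process at risk: hydroxide may attack the cyclobutenone carbonyl and cleave the strained ring, or open the pyranone, instead of substituting at the β-carbon. The fallback sets out from 6 and returns at 12; the benzyl group is brought in on the squarate before the pyranone is attached.
- Partial hydrolysis of 6 (NaOH, 1 equiv, MeOH/H2O, 0 °C; then HCl) gives 3-hydroxy-4-methoxycyclobut-3-ene-1,2-dione F10.
- Mitsunobu benzylation (BnOH, PPh3, DIAD, THF) gives 3-(benzyloxy)-4-methoxycyclobut-3-ene-1,2-dione F11.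
- Addition of 7 followed by MeOTf should give 12 together with its regioisomer 2-(benzyloxy)-3,4-dimethoxy-4-{5-methoxy-4-oxo-6-[3,4,5-tris(benzyloxy)phenyl]-4H-pyran-2-yl}cyclobut-2-en-1-one F12, because the two carbonyls of F11 are not differentiated.
- 12 is separated by chromatography and enters step 7; the price is the material that ends up as F12.

**Further compounds**

F1 | step 7 | 2,3,4-trimethoxy-4-(1-methoxyethenyl)cyclobut-2-en-1-one | COC(=C)C1(OC)C(OC)=C(OC)C1=O
F2 | step 7 | lithium 2,4-dimethoxy-4-(1-methoxyethenyl)-3-oxocyclobut-1-en-1-olate | [Li+].[O-]C1=C(OC)C(=O)C1(OC)C(=C)OC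
F3 | step 7 | 3-(benzyloxy)-2,4-dimethoxy-4-(1-methoxyethenyl)cyclobut-2-en-1-one | COC(=C)C1(OC)C(OCc2ccccc2)=C(OC)C1=O
F4 | step 7 | 3-(benzyloxy)-2,4,5-trimethoxyphenol | COc1cc(O)c(OC)c(OCc2ccccc2)c1OC
F5 | step 7 | 1-[4-(benzyloxy)-2-hydroxy-3,5,6-trimethoxyphenyl]-2-methoxyethan-1-one | COCC(=O)c1c(O)c(OC)c(OCc2ccccc2)c(OC)c1OC
F6 | step 7 | 1-[4-(benzyloxy)-2-hydroxy-3,5,6-trimethoxyphenyl]-2-methoxy-3-[3,4,5-tris(benzyloxy)phenyl]propane-1,3-dione | COC(C(=O)c1cc(OCc2ccccc2)c(OCc2ccccc2)c(OCc2ccccc2)c1)C(=O)c1c(O)c(OC)c(OCc2ccccc2)c(OC)c1OC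
F7 | step 7 | 7-(benzyloxy)-3,5,6,8-tetramethoxy-2-[3,4,5-tris(benzyloxy)phenyl]-4H-chromen-4-one | COc1c(OCc2ccccc2)c(OC)c2oc(-c3cc(OCc4ccccc4)c(OCc4ccccc4)c(OCc4ccccc4)c3)c(OC)c(=O)c2c1OC
F8 | step 4 | chloro{5-methoxy-4-oxo-6-[3,4,5-tris(benzyloxy)phenyl]-4H-pyran-2-yl}zinc | Cl[Zn]c1cc(=O)c(OC)c(-c2cc(OCc3ccccc3)c(OCc3ccccc3)c(OCc3ccccc3)c2)o1
F9 | step 4 | 2-iodo-5-methoxy-6-[3,4,5-tris(benzyloxy)phenyl]-4H-pyran-4-one | Ic1cc(=O)c(OC)c(-c2cc(OCc3ccccc3)c(OCc3ccccc3)c(OCc3ccccc3)c2)o1
F10 | step 5 | 3-hydroxy-4-methoxycyclobut-3-ene-1,2-dione | COC1=C(O)C(=O)C1=O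
F11 | step 5 | 3-(benzyloxy)-4-methoxycyclobut-3-ene-1,2-dione | COC1=C(OCc2ccccc2)C(=O)C1=O
F12 | step 5 | 2-(benzyloxy)-3,4-dimethoxy-4-{5-methoxy-4-oxo-6-[3,4,5-tris(benzyloxy)phenyl]-4H-pyran-2-yl}cyclobut-2-en-1-one | COC1=C(OCc2ccccc2)C(=O)C1(OC)c1cc(=O)c(OC)c(-c2cc(OCc3ccccc3)c(OCc3ccccc3)c(OCc3ccccc3)c2)o1
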